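**Retrosynthetic overview** (eudesmane numbering)
1. Feature: the ring-fusion carbons C10 (quaternary, bearing C14) and C5 are neighbours. They are flanked by C1 and C4, and ring A carries oxygen at C3. This C1–C10(CH3)=C5–C4 array maps onto the methyl-bearing double bond of 2-methoxy-5-methyl-1,4-benzoquinone, so ring A is bought as the quinone.
2. Key disconnection: C5–C6 and C9–C10. One intermolecular Diels–Alder reaction closes ring B with a butadiene that carries a ketal-masked acetyl group (C11/C13) on the future C7.
3. Endgame: the 5α-OOH/4(15)-ene comes from a singlet-oxygen ene reaction of the C4=C5 alkene, the angelate from the 3β-alcohol, and the alcohol from the 4-en-3-one.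
4. Middle: C15 enters by methyl cross-coupling at the C4 enol triflate, which also flattens C5. The C1 oxygen leaves through reduction/transposition to the 1,4-dien-3-one followed by CuH reduction. C7 is set by acetyl equilibration, and the acrylate comes from carbonylation of the C11 enol triflate.
5. Ring order: ring A is preformed as the quinone, and ring B is formed in the key step.

Key step: step 6

Assumption: the sense of induction in step 6 is assigned from the stacking model of the (S)-catalyst; if the opposite sense were found, the equally accessible (R)-catalyst would be used.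

**Step 1**
Reactants: 1 2-methyl-1,4-benzoquinone (two equivalents, the second as oxidant)
Product: 3 2-methoxy-5-methyl-1,4-benzoquinone, via 2-methoxy-5-methylbenzene-1,4-diol 2 (not isolated)
Conditions: ZnCl2, MeOH, reflux
Reagents that add atoms: methanol, CO
Why: Lewis-acid-promoted Michael-type addition of methanol should occur at C5, the β-carbon of the carbonyl that the methyl group does not deactivate, and a second equivalent of 1 then oxidises hydroquinone 2 (oxidative alkoxylation of a quinone).

**Step 2**
Reactants: 4 methyl vinyl ketone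
Product: 5 3,4-dibromobutan-2-one (racemic)
Conditions: Br2, CH2Cl2, −78 → 0 °C
Reagents that add atoms: bromine, BrBr
Why: Electrophilic anti addition of bromine masks the polymerisable, Michael-reactive double bond so that the ketone can be ketalised cleanly.

**Step 3**
Reactants: 5 3,4-dibromobutan-2-one
Product: 6 2-(1,2-dibromoethyl)-2-methyl-1,3-dioxolane (racemic)
Conditions: HOCH2CH2OH, TsOH (cat.), benzene, reflux, azeotropic removal of water
Reagents that add atoms: ethane-1,2-diol, OCCO
Why: Acid-catalysed ketalisation of an electrophilic α-bromoketone should proceed normally, and no conjugate addition of the diol can compete because the alkene is masked.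

**Step 4**
Reactants: 6 2-(1,2-dibromoethyl)-2-methyl-1,3-dioxolane
Product: 7 2-(1-bromoethenyl)-2-methyl-1,3-dioxolane
Conditions: KOt-Bu (1.05 equiv), THF, 0 °C
Reagents that add atoms: none
Why: E2 dehydrobromination removes the more acidic CHBr hydrogen next to the oxygenated carbon and expels the primary bromide, the known bias of vicinal dibromides with an adjacent oxygen function toward 2-bromo-1-alkenes.

**Step 5**
Reactants: 7 2-(1-bromoethenyl)-2-methyl-1,3-dioxolane; 8 tributyl(vinyl)stannane
Product: 9 2-(2-methyl-1,3-dioxolan-2-yl)buta-1,3-diene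
Conditions: Pd(PPh3)4 (cat.), CuI (cat.), CsF, DMF, 45 °C; distillation, storage cold over BHT
Reagents that add atoms: none
Why: Stille coupling of a vinyl bromide with a vinylstannane at zerovalent palladium is reliable, and fluoride activation allows a mild temperature and removes tin as an insoluble fluoride.

**Step 6**
Reactants: 3 2-methoxy-5-methyl-1,4-benzoquinone; 9 2-(2-methyl-1,3-dioxolan-2-yl)buta-1,3-diene
Product: 10 (4aR,8aS)-2-methoxy-4a-methyl-7-(2-methyl-1,3-dioxolan-2-yl)-4a,5,8,8a-tetrahydronaphthalene-1,4-dione (eudesmane numbering: 5S,10R; 10β-methyl and 5β-H, cis-fused; C1 and C4 ketones, C3 OMe, C7=C8)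
Conditions: (S)-3,3-diphenyl-1-(2-methylphenyl)tetrahydro-1H,3H-pyrrolo[1,2-c][1,3,2]oxazaborole·HNTf2 (20 mol %), CH2Cl2, −78 → −40 °C
Reagents that add atoms: none
Why: The mechanism is a concerted, asynchronous, normal-electron-demand [4+2] cycloaddition of the diene (C6=C7–C8=C9) to the C5=C10 bond of the boron-bound quinone, and the closest known reaction type is the enantioselective quinone Diels–Alder reaction under N-protonated oxazaborolidine catalysis, the chiral counterpart of the BF3-promoted additions known for 3. Ring B is closed in the intermolecular mode from four diene carbons and two quinone carbons, with C5–C6 forming ahead of C9–C10. Site selectivity comes from the methoxy group, which turns C2=C3 into a vinylogous ester and leaves the methyl-bearing C5=C10 bond as the only competent dienophile. Regioselectivity comes from the monodentate boron sitting on the more basic C1 oxygen (the vinylogous-ester carbonyl, at the lone pair syn to C2–H), which makes C5 the β-carbon of the activated enone, so that the diene CH2 next to the substituted carbon (larger HOMO coefficient) bonds there and the ketal carbon ends on C7, not C8. C10 is controlled by the catalyst, because the bound quinone stacks one face on a phenyl group of the CPh2 unit and the diene must take the open face, whereas C5 follows from suprafacial addition to a ring double bond, so the cis fusion needs no endo/exo preference (the diene has no terminal substituent) and C5 is erased again in step 7. Low temperature and an exact 1:1 match of oxazaborolidine and HNTf2 keep free acid away from the allylic dioxolane.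

**Step 7**
Reactants: 10 cis-fused adduct
Product: 12 (10R)-11,11-ethylenedioxy-3-methoxy-1-oxo-12-noreudesma-2,4,7-trien-4-yl triflate, via potassium C4-dienolate 11 (not isolated)
Conditions: KN(SiMe3)2, THF, −78 °C; PhNTf2, −78 °C → rt
Reagents that add atoms: N-phenylbis(trifluoromethanesulfonimide), O=S(=O)(N(c1ccccc1)S(=O)(=O)C(F)(F)F)C(F)(F)F; KN(SiMe3)2, [K+].C[Si](C)(C)[N-][Si](C)(C)C (potassium kept in 11 only)
Why: In this enol triflate formation C5–H is the only enolisable hydrogen (C10 is quaternary, C2–H is vinylic), so a single regioisomer should form and the temporary C5 centre is flattened.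

**Step 8**
Reactants: 12 C4 enol triflate
Product: 13 (10R)-11,11-ethylenedioxy-3-methoxy-12-noreudesma-2,4,7-trien-1-one (C15 methyl on C4)
Conditions: Me2Zn, PdCl2(dppf) (cat.), THF, 0 → 50 °C
Reagents that add atoms: dimethylzinc, C[Zn]C
Why: Negishi coupling places the small methyl group on C4 without any positional ambiguity of the C4=C5 alkene, and Me2Zn does not add to the deactivated C1 carbonyl without activation.

**Step 9**
Reactants: 13 methylated dienone ketal
Product: 14 (10R)-3-methoxy-12-noreudesma-2,4,7-triene-1,11-dione (7-acetyl, C7=C8)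
Conditions: PPTS (cat.), THF–H2O, 40 °C
Reagents that add atoms: water, O
Why: In this acid-catalysed ketal hydrolysis the allylic dioxolane ionises to a conjugated oxocarbenium ion much faster than the vinylogous methyl ester of ring A is attacked by water.

**Step 10**
Reactants: 14 acetyl enone
Product: 15 (10R)-3-methoxy-12-noreudesma-2,4-diene-1,11-dione (mixture of C7 epimers)
Conditions: [CuH(PPh3)]6, H2O, degassed toluene, rt
Reagents that add atoms: none
Why: Conjugate reduction by the phosphine-stabilised copper hydride delivers hydride to the unhindered C8 of the acetyl enone, while ring A is protected by its β-methoxy group and its fully substituted C5 terminus.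

**Step 11**
Reactants: 15 C7 epimer mixture
Product: 16 (7R,10R)-3-methoxy-12-noreudesma-2,4-diene-1,11-dione (7β-acetyl, equatorial)
Conditions: NaOMe (cat.), MeOH, rt; minor epimer separated and resubmitted
Reagents that add atoms: none
Why: Enolate-mediated epimerisation under thermodynamic control places the acetyl group equatorial on the ring B chair, and with the axial 10β-methyl group fixed this is the 7β position, so C10 dictates C7 (methoxide exchange at C3 is degenerate).

**Step 12**
Reactants: 16 7β-acetyl compound
Product: 18 (7R,10R)-3-methoxy-1-oxo-12-noreudesma-2,4,11(13)-trien-11-yl triflate, via potassium C11-enolate 17 (not isolated)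
Conditions: KN(SiMe3)2 (1.05 equiv), THF, −78 °C; N-(5-chloropyridin-2-yl)bis(trifluoromethanesulfonimide), −78 °C
Reagents that add atoms: N-(5-chloropyridin-2-yl)bis(trifluoromethanesulfonimide), O=S(=O)(N(c1ccc(Cl)cn1)S(=O)(=O)C(F)(F)F)C(F)(F)F; KN(SiMe3)2, [K+].C[Si](C)(C)[N-][Si](C)(C)C (potassium kept in 17 only)
Why: Kinetic enolate formation and O-triflation should take the unhindered CH3 through a carbonyl-bound base, since ring A has no α-hydrogen and its remote C6–H cannot use such a cyclic transition state, and fast trapping at −78 °C leaves C7 untouched.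

**Step 13**
Reactants: 18 C11 enol triflate
Product: 20 (7R,10S)-3-oxo-12-noreudesma-1,4,11(13)-trien-11-yl triflate, via C1 allylic alcohol 19 (not isolated)
Conditions: i-Bu2AlH, CH2Cl2, −78 °C; then 1 M HCl, THF, 0 °C → rt
Reagents that add atoms: water, O
Why: In this Stork–Danheiser-type transposition, 1,2-reduction of the vinylogous ester is followed by acid ionisation of the C1 hydroxyl to a methoxy-stabilised cation, and hydrolysis at C3 gives the cross-conjugated 1,4-dien-3-one, while the vinyl triflate is inert to both reagents.

**Step 14**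
Reactants: 20 1,4-dien-3-one
Product: 21 (7R,10S)-3-oxo-12-noreudesma-4,11(13)-dien-11-yl triflate
Conditions: [CuH(PPh3)]6, H2O, degassed toluene, rt
Reagents that add atoms: none
Why: Conjugate reduction of a cross-conjugated dienone by copper hydride takes the disubstituted C1=C2 bond and leaves the tetrasubstituted C4=C5 bond, and it is done before the acrylate, itself a good acceptor, exists.

**Step 15**
Reactants: 21 4-en-3-one triflate
Product: 22 methyl (7R,10S)-3-oxoeudesma-4,11(13)-dien-12-oate
Conditions: CO (1 atm), Pd(OAc)2 (cat.), Ph2P(CH2)3PPh2, Et3N, MeOH–DMF, 50 °C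
Reagents that add atoms: carbon monoxide, [C-]#[O+]; methanol, CO
Why: Palladium-catalysed methoxycarbonylation of a vinyl triflate (oxidative addition, CO insertion, methanolysis) gives the α-substituted acrylate with the double bond fixed at C11=C13.

**Step 16**
Reactants: 22 keto acrylate
Product: 23 methyl (3S,7R,10S)-3β-hydroxyeudesma-4,11(13)-dien-12-oate
Conditions: NaBH4, CeCl3·7H2O, MeOH, −20 °C
Reagents that add atoms: none
Why: Luche 1,2-reduction touches only the C3 ketone, and axial hydride delivery from the α face of the half-chair, unhindered because C5 is sp2, should give the equatorial 3β-alcohol.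

**Step 17**
Reactants: 23 3β-alcohol; 24 angelic acid, (Z)-2-methylbut-2-enoic acid
Product: 26 methyl (3S,7R,10S)-3β-angeloyloxyeudesma-4,11(13)-dien-12-oate, via angelic 2,4,6-trichlorobenzoic anhydride 25 (not isolated)
Conditions: 24, 2,4,6-trichlorobenzoyl chloride, Et3N, toluene, rt; then 23, 80 °C (no DMAP)
Reagents that add atoms: 2,4,6-trichlorobenzoyl chloride, O=C(Cl)c1c(Cl)cc(Cl)cc1Cl (atoms kept in 25 only)
Why: Yamaguchi-type mixed-anhydride esterification without a nucleophilic catalyst is the variant known to transfer the angeloyl group without Z→E isomerisation, and C3 is retained because its C–O bond is not touched.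

**Step 18**
Reactants: 26 3β-angelate
Product: 27 methyl (3S,5S,7R,10S)-3β-angeloyloxy-5α-hydroperoxyeudesma-4(15),11(13)-dien-12-oate (target)
Conditions: O2, tetraphenylporphyrin (cat.), visible light, CH2Cl2, −20 °C; no reductive work-up
Reagents that add atoms: dioxygen, O=O
Why: In the Schenck ene reaction singlet oxygen attacks the only electron-rich alkene (C4=C5) from the α face, opposite the axial 10β-methyl and the 3β-ester, bonds to C5 and takes a C15 hydrogen (on that face C6 offers only an in-plane hydrogen and H3α is deactivated by the geminal acyloxy group), which sets 5α-OOH with a trans fusion and moves the alkene to C4=C15.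

**Compound list**
1 | 2-methyl-1,4-benzoquinone | CC1=CC(=O)C=CC1=O | starting material
2 | 2-methoxy-5-methylbenzene-1,4-diol | COc1cc(O)c(C)cc1O | intermediate
3 | 2-methoxy-5-methyl-1,4-benzoquinone | COC1=CC(=O)C(C)=CC1=O | intermediate
4 | methyl vinyl ketone | C=CC(C)=O | starting material
5 | 3,4-dibromobutan-2-one | CC(=O)C(Br)CBr | intermediate
6 | 2-(1,2-dibromoethyl)-2-methyl-1,3-dioxolane | CC1(OCCO1)C(Br)CBr | intermediate
7 | 2-(1-bromoethenyl)-2-methyl-1,3-dioxolane | C=C(Br)C1(C)OCCO1 | intermediate
8 | tributyl(vinyl)stannane | C=C[Sn](CCCC)(CCCC)CCCC | starting material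
9 | 2-(2-methyl-1,3-dioxolan-2-yl)buta-1,3-diene | C=CC(=C)C1(C)OCCO1 | intermediate
10 | cis-fused adduct (5S,10R) | COC1=CC(=O)[C@]2(C)CC=C(C3(C)OCCO3)C[C@@H]2C1=O | intermediate
11 | potassium C4-dienolate of 10 | COC1=CC(=O)[C@]2(C)CC=C(C3(C)OCCO3)CC2=C1[O-].[K+] | intermediate
12 | C4 enol triflate (10R) | COC1=CC(=O)[C@]2(C)CC=C(C3(C)OCCO3)CC2=C1OS(=O)(=O)C(F)(F)F | intermediate
13 | 3-methoxy-4-methyl-2,4,7-trien-1-one ketal (10R) | COC1=CC(=O)[C@]2(C)CC=C(C3(C)OCCO3)CC2=C1C | intermediate
14 | 7-acetyl-2,4,7-trien-1-one (10R) | COC1=CC(=O)[C@]2(C)CC=C(C(C)=O)CC2=C1C | intermediate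
15 | 7-acetyl-2,4-dien-1-one, C7 epimers (10R) | COC1=CC(=O)[C@]2(C)CCC(C(C)=O)CC2=C1C | intermediate
16 | 7β-acetyl-2,4-dien-1-one (7R,10R) | COC1=CC(=O)[C@]2(C)CC[C@@H](C(C)=O)CC2=C1C | intermediate
17 | potassium C11-enolate of 16 | C=C([O-])[C@@H]1CC[C@@]2(C)C(=O)C=C(OC)C(C)=C2C1.[K+] | intermediate
18 | C11 enol triflate, ring A methoxydienone (7R,10R) | C=C(OS(=O)(=O)C(F)(F)F)[C@@H]1CC[C@@]2(C)C(=O)C=C(OC)C(C)=C2C1 | intermediate
19 | C1 allylic alcohol (C1 epimers) | C=C(OS(=O)(=O)C(F)(F)F)[C@@H]1CC[C@@]2(C)C(O)C=C(OC)C(C)=C2C1 | intermediate
20 | 1,4-dien-3-one triflate (7R,10S) | C=C(OS(=O)(=O)C(F)(F)F)[C@@H]1CC[C@@]2(C)C=CC(=O)C(C)=C2C1 | intermediate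
21 | 4-en-3-one triflate (7R,10S) | C=C(OS(=O)(=O)C(F)(F)F)[C@@H]1CC[C@@]2(C)CCC(=O)C(C)=C2C1 | intermediate
22 | methyl 3-oxoeudesma-4,11(13)-dien-12-oate (7R,10S) | C=C(C(=O)OC)[C@@H]1CC[C@@]2(C)CCC(=O)C(C)=C2C1 | intermediate
23 | methyl 3β-hydroxyeudesma-4,11(13)-dien-12-oate (3S,7R,10S) | C=C(C(=O)OC)[C@@H]1CC[C@@]2(C)CC[C@H](O)C(C)=C2C1 | intermediate
24 | angelic acid | C/C=C(/C)C(=O)O | starting material
25 | angelic 2,4,6-trichlorobenzoic anhydride | C/C=C(/C)C(=O)OC(=O)c1c(Cl)cc(Cl)cc1Cl | intermediate
26 | methyl 3β-angeloyloxyeudesma-4,11(13)-dien-12-oate (3S,7R,10S) | C=C(C(=O)OC)[C@@H]1CC[C@@]2(C)CC[C@H](OC(=O)/C(C)=C\C)C(C)=C2C1 | intermediate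
27 | methyl 3β-angeloyloxy-5α-hydroperoxyeudesma-4(15),11(13)-dien-12-oate (3S,5S,7R,10S) | C=C(C(=O)OC)[C@@H]1CC[C@@]2(C)CC[C@H](OC(=O)/C(C)=C\C)C(=C)[C@]2(OO)C1 | target

**Total step count:** 18. **Longest linear sequence:** 17 steps (steps 2–18, from methyl vinyl ketone 4).

**Steps most likely to fail**

1. **Step 6.**
   - What may go wrong: facial discrimination may be weak, because the boron is anchored on the C2–H side of the C1 carbonyl and the reacting C5=C10 bond lies away from the shielding phenyl group. The C7/C8 orientation may erode, because the ketal-bearing carbon is only a weak director. Adventitious acid may ionise the dioxolane and oligomerise the diene.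
   - Fallback (resolution in place of asymmetric catalysis): it sets out from 3 and 9. These are combined under achiral BF3·OEt2 (CH2Cl2, −78 °C), the monodentate acid for which this orientation is established. This should give 10 together with its mirror image, the (5R,10S)-adduct F1. The two are separated by preparative chromatography on a polysaccharide-based chiral stationary phase, and the route is rejoined at 10.

2. **Step 18.**
   - What may go wrong: hydrogen abstraction may occur at C3 or C6 instead of C15. Oxygenation may be slow because the allylic ester lowers the nucleophilicity of the alkene. The angelate may isomerise during long irradiation, and the hydroperoxide may undergo allylic migration.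
   - Fallback (oxygenation before acylation, with the hydroperoxide masked): it sets out from 23.
     - Silylation (t-BuMe2SiCl, imidazole, DMF) should give the 3β-silyl ether F3.
     - Its more electron-rich alkene is photooxygenated as in step 18 to the 5α-hydroperoxide F4.
     - 2-Methoxypropene with catalytic PPTS masks the OOH group as the 2-methoxyprop-2-yl peroxyketal F5.
     - Bu4NF buffered with AcOH frees the 3β-alcohol F6.
     - Acylation with anhydride 25 (made from 24 as in step 17; toluene, 60 °C) gives the angelate peroxyketal F7.
     - AcOH–THF–H2O at rt releases the hydroperoxide, and the route is rejoined at 27.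

3. **Step 8.**
   - What may go wrong: oxidative addition and transmetalation may be sluggish at a triflate flanked by the methoxy carbon and a fully substituted C5 next to quaternary C10. Sulfur–oxygen cleavage back to the ketone or reduction to C4–H could then compete.
   - Fallback (carbonyl addition and elimination in place of cross-coupling; it also bypasses step 7): it sets out from 10. MeLi/CeCl3 (THF, −78 °C) should add from the convex face to C4, the only true ketone, since C1 is a neopentyl vinylogous ester. This gives the 4β-methyl-4α-carbinol F2. SOCl2/pyridine (0 °C) then removes the hydroxyl together with the anti-disposed 5β-hydrogen, and the route is rejoined at 13.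

**Further compounds**
F1 | step 6 | (5R,10S)-adduct, mirror image of 10 | COC1=CC(=O)[C@@]2(C)CC=C(C3(C)OCCO3)C[C@H]2C1=O
F2 | step 8 | 4α-hydroxy-4β-methyl adduct of 10 | COC1=CC(=O)[C@]2(C)CC=C(C3(C)OCCO3)C[C@@H]2[C@]1(C)O
F3 | step 18 | methyl 3β-(tert-butyldimethylsilyloxy)eudesma-4,11(13)-dien-12-oate | C=C(C(=O)OC)[C@@H]1CC[C@@]2(C)CC[C@H](O[Si](C)(C)C(C)(C)C)C(C)=C2C1
F4 | step 18 | methyl 3β-(tert-butyldimethylsilyloxy)-5α-hydroperoxyeudesma-4(15),11(13)-dien-12-oate | C=C(C(=O)OC)[C@@H]1CC[C@@]2(C)CC[C@H](O[Si](C)(C)C(C)(C)C)C(=C)[C@]2(OO)C1
F5 | step 18 | 2-methoxyprop-2-yl peroxyketal of F4 | C=C(C(=O)OC)[C@@H]1CC[C@@]2(C)CC[C@H](O[Si](C)(C)C(C)(C)C)C(=C)[C@]2(OOC(C)(C)OC)C1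
F6 | step 18 | 3β-hydroxy peroxyketal | C=C(C(=O)OC)[C@@H]1CC[C@@]2(C)CC[C@H](O)C(=C)[C@]2(OOC(C)(C)OC)C1
F7 | step 18 | 3β-angeloyloxy peroxyketal | C=C(C(=O)OC)[C@@H]1CC[C@@]2(C)CC[C@H](OC(=O)/C(C)=C\C)C(=C)[C@]2(OOC(C)(C)OC)C1
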